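**Retrosynthetic overview**
1. Both rings, the three stereocentres (C5, C9, C10) and the 8(17)-methylene are taken intact from (−)-andrographolide (ent-labdane series). No ring is formed in the route; only ring A and the side chain are edited.
2. Target ⇒ O-acetylation of triene diol 12 ⇒ two Wittig olefinations (C14=C15, then E-C12=C13) back to C12 aldehyde 10.
3. C18–O bond ⇒ hydroxyl-directed oxygenation of the geminal methyl C18–H from the C19 carbinol of 6 (the key bond formation).
4. C3 methylene ⇒ radical deoxygenation of the 3,19-diol through cyclic thionocarbonate 4.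
5. Masked C12 aldehyde 3 ⇒ chemoselective oxidative cleavage of the conjugated C12=C13 bond of andrographolide.

Assumption: bulk (−)-andrographolide (from Andrographis paniculata) is taken as the cheap commercial starting material; its 5S,9R,10S configuration is that of the target, so no stereocentre has to be created.

Labdane numbering is used throughout (C18 = equatorial methyl on C4, C19 = axial CH2O on C4, C17 = exocyclic methylene carbon).

Step 1
Reactants: 1 (−)-andrographolide
Product: 2 (3R,4R,5S,9R,10S)-3,19-dihydroxy-13,14,15,16-tetranorlabd-8(17)-en-12-al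
Conditions: KMnO4 (1.4 equiv), MgSO4, acetone/H2O 4:1, −15 °C, 30 min; aq. NaHSO3 quench
Reagents that add atoms: potassium permanganate, [K+].[O-][Mn](=O)(=O)=O
Why: Permanganate oxidative cleavage of the conjugated, electron-poor C12=C13 bond, which MnO4− attacks faster than the isolated, hindered exocyclic C8=C17 bond; buffered, cold and with limited oxidant the aldehyde survives, and C3, C4, C5, C9 and C10 are untouched.

Step 2
Reactants: 2 (3R,4R,5S,9R,10S)-3,19-dihydroxy-13,14,15,16-tetranorlabd-8(17)-en-12-al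
Product: 3 (3R,4R,5S,9R,10S)-12,12-dimethoxy-13,14,15,16-tetranorlabd-8(17)-ene-3,19-diol
Conditions: MeOH, PPTS (0.1 equiv), 3 Å MS, rt
Reagents that add atoms: methanol, CO
Why: Acid-catalysed acetalisation masks the aldehyde against the tin hydride, hydrosilane and peroxide used next; no stereocentre is involved.

Step 3
Reactants: 3 (3R,4R,5S,9R,10S)-12,12-dimethoxy-13,14,15,16-tetranorlabd-8(17)-ene-3,19-diol
Product: 4 (3R,4R,5S,9R,10S)-12,12-dimethoxy-13,14,15,16-tetranorlabd-8(17)-ene-3,19-diyl cyclic thionocarbonate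
Conditions: 1,1'-thiocarbonyldiimidazole (1.5 equiv), DMAP (0.2 equiv), PhMe, 80 °C
Reagents that add atoms: 1,1'-thiocarbonyldiimidazole, S=C(n1ccnc1)n1ccnc1
Why: Thiocarbonylation of the 1,3-diol closes the six-membered cyclic thionocarbonate across the equatorial C3 hydroxyl and the axial C19 hydroxymethyl, the same pair that gives the 3,19-acetonide of andrographolide.

Step 4
Reactants: 4 (3R,4R,5S,9R,10S)-12,12-dimethoxy-13,14,15,16-tetranorlabd-8(17)-ene-3,19-diyl cyclic thionocarbonate
Product: 6 (4R,5S,9R,10S)-12,12-dimethoxy-13,14,15,16-tetranorlabd-8(17)-en-19-ol, via stannyl thiocarbonate 5 (not isolated)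
Conditions: Bu3SnH (2 equiv, slow addition), AIBN (0.2 equiv), PhMe, 110 °C; then 1 M NaOH, THF/MeOH, rt
Reagents that add atoms: none
Why: Barton–McCombie-type radical deoxygenation of a cyclic thionocarbonate: the stannyl radical adds to sulfur, the ring opens at C3–O to the secondary radical rather than at C19–O (primary neopentyl radical), Bu3SnH delivers hydrogen to C3 and hydrolysis frees the C19 carbinol; C3 stops being a stereocentre and C4 is retained.

Step 5
Reactants: 6 (4R,5S,9R,10S)-12,12-dimethoxy-13,14,15,16-tetranorlabd-8(17)-en-19-ol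
Product: 9 (5S,9R,10S)-12,12-dimethoxy-13,14,15,16-tetranorlabd-8(17)-ene-18,19-diol, via hydridosilyl ether 7 (not isolated), via spiro-oxasilolane 8 (not isolated)
Conditions: Et2SiH2 (1.5 equiv), [Ir(cod)OMe]2 (0.5 mol%), THF, rt, then evaporate; [Ir(cod)OMe]2 (2 mol%), 3,4,7,8-Me4-1,10-phenanthroline (5 mol%), norbornene (1.2 equiv), THF, 80 °C; then 30% H2O2, KHCO3, THF/MeOH, 50 °C
Reagents that add atoms: hydrogen peroxide, OO
Why: Proposed new method: iridium-catalysed γ-C(sp3)–H silylation directed by the hydridosilyl ether of a primary, neopentylic carbinol onto its own geminal methyl, followed by Tamao–Fleming oxidation (closest known reaction: the same silylation/oxidation directed by secondary and tertiary carbinols, for example from a C3 hydroxyl onto the equatorial C4 methyl of triterpenoids); the Si–H of 7 adds to the iridium phenanthroline catalyst, the iridium silyl cleaves the only primary C–H bond that can close a five-membered ring (C18; C3–H2 is secondary and C20 would need a seven-membered ring), C–Si reductive elimination gives 8 with norbornene taking up the hydrogen, and peroxide oxidation of the C–Si bond forms the C18–O bond; the quaternary C4 (Thorpe–Ingold effect) and the hindered axial carbinol (little dialkoxysilane) favour the sequence, C4 becomes non-stereogenic and C5, C9, C10 are untouched.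

Step 6
Reactants: 9 (5S,9R,10S)-12,12-dimethoxy-13,14,15,16-tetranorlabd-8(17)-ene-18,19-diol
Product: 10 (5S,9R,10S)-18,19-dihydroxy-13,14,15,16-tetranorlabd-8(17)-en-12-al
Conditions: AcOH/THF/H2O 3:1:1, 40 °C
Reagents that add atoms: water, O
Why: Mild aqueous-acid acetal hydrolysis releases the aldehyde; the exocyclic alkene and the diol tolerate dilute acetic acid, and C9 is not alpha to the carbonyl so it cannot epimerise.

Step 7
Reactants: 10 (5S,9R,10S)-18,19-dihydroxy-13,14,15,16-tetranorlabd-8(17)-en-12-al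
Product: 11 (5S,9R,10S,12E)-18,19-dihydroxy-15-norlabda-8(17),12-dien-14-al
Conditions: Ph3P=C(Me)CHO (1.5 equiv), PhMe, 90 °C
Reagents that add atoms: 2-(triphenylphosphoranylidene)propanal, CC(C=O)=P(c1ccccc1)(c1ccccc1)c1ccccc1
Why: Wittig olefination with a stabilised ylide gives the (E)-2-methyl enal (CHO trans to C11) with high selectivity, which sets the C12=C13 geometry; the free hydroxyls do not interfere.

Step 8
Reactants: 11 (5S,9R,10S,12E)-18,19-dihydroxy-15-norlabda-8(17),12-dien-14-al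
Product: 12 (5S,9R,10S,12E)-labda-8(17),12,14-triene-18,19-diol
Conditions: Ph3PCH3Br (4 equiv), KOtBu (3.8 equiv), THF, 0 °C; then 11, −78 → 0 °C
Reagents that add atoms: methyltriphenylphosphonium bromide, C[P+](c1ccccc1)(c1ccccc1)c1ccccc1.[Br-]
Why: Wittig methylenation of the enal carbonyl completes the (12E)-3-methylpenta-2,4-dienyl chain; excess ylide covers the two hydroxyls and the C12=C13 geometry is not touched.

Step 9
Reactants: 12 (5S,9R,10S,12E)-labda-8(17),12,14-triene-18,19-diol
Product: 13 (5S,9R,10S,12E)-labda-8(17),12,14-triene-18,19-diyl diacetate (CNP0129553.1)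
Conditions: Ac2O (4 equiv), pyridine, DMAP (0.1 equiv), CH2Cl2, rt
Reagents that add atoms: acetic anhydride, CC(=O)OC(C)=O
Why: DMAP-catalysed O-acetylation of the two neopentylic primary hydroxyls; the triene and all stereocentres are unaffected.

**Compound list**
1 | (−)-andrographolide, (3E,4S)-3-{2-[(1R,4aS,5R,6R,8aS)-6-hydroxy-5-(hydroxymethyl)-5,8a-dimethyl-2-methylidenedecahydronaphthalen-1-yl]ethylidene}-4-hydroxyoxolan-2-one | O=C3OC[C@@H](O)/C3=C\C[C@@H]1C(=C)CC[C@@H]2[C@](C)(CO)[C@H](O)CC[C@@]12C | starting material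
2 | (3R,4R,5S,9R,10S)-3,19-dihydroxy-13,14,15,16-tetranorlabd-8(17)-en-12-al | O=CC[C@@H]1C(=C)CC[C@@H]2[C@](C)(CO)[C@H](O)CC[C@@]12C | intermediate
3 | (3R,4R,5S,9R,10S)-12,12-dimethoxy-13,14,15,16-tetranorlabd-8(17)-ene-3,19-diol | COC(OC)C[C@@H]1C(=C)CC[C@@H]2[C@](C)(CO)[C@H](O)CC[C@@]12C | intermediate
4 | (3R,4R,5S,9R,10S)-12,12-dimethoxy-13,14,15,16-tetranorlabd-8(17)-ene-3,19-diyl cyclic thionocarbonate | COC(OC)C[C@@H]1C(=C)CC[C@@H]2[C@]3(C)COC(=S)O[C@@H]3CC[C@@]12C | intermediate
5 | O-[(4R,5S,9R,10S)-12,12-dimethoxy-13,14,15,16-tetranorlabd-8(17)-en-19-yl] S-(tributylstannyl) thiocarbonate | COC(OC)C[C@@H]1C(=C)CC[C@@H]2[C@](C)(COC(=O)S[Sn](CCCC)(CCCC)CCCC)CCC[C@@]12C | intermediate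
6 | (4R,5S,9R,10S)-12,12-dimethoxy-13,14,15,16-tetranorlabd-8(17)-en-19-ol | COC(OC)C[C@@H]1C(=C)CC[C@@H]2[C@](C)(CO)CCC[C@@]12C | intermediate
7 | 19-O-(diethylsilyl) ether of 6 (4R,5S,9R,10S; Si–H retained) | COC(OC)C[C@@H]1C(=C)CC[C@@H]2[C@](C)(CO[SiH](CC)CC)CCC[C@@]12C | intermediate
8 | (4S,5S,9R,10S) spiro-oxasilolane of 6 with SiEt2 bridging O19 and C18 | COC(OC)C[C@@H]1C(=C)CC[C@@H]2[C@]3(CO[Si](CC)(CC)C3)CCC[C@@]12C | intermediate
9 | (5S,9R,10S)-12,12-dimethoxy-13,14,15,16-tetranorlabd-8(17)-ene-18,19-diol | COC(OC)C[C@@H]1C(=C)CC[C@@H]2C(CO)(CO)CCC[C@@]12C | intermediate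
10 | (5S,9R,10S)-18,19-dihydroxy-13,14,15,16-tetranorlabd-8(17)-en-12-al | O=CC[C@@H]1C(=C)CC[C@@H]2C(CO)(CO)CCC[C@@]12C | intermediate
11 | (5S,9R,10S,12E)-18,19-dihydroxy-15-norlabda-8(17),12-dien-14-al | O=C/C(C)=C/C[C@@H]1C(=C)CC[C@@H]2C(CO)(CO)CCC[C@@]12C | intermediate
12 | (5S,9R,10S,12E)-labda-8(17),12,14-triene-18,19-diol | C=C/C(C)=C/C[C@@H]1C(=C)CC[C@@H]2C(CO)(CO)CCC[C@@]12C | intermediate
13 | (5S,9R,10S,12E)-labda-8(17),12,14-triene-18,19-diyl diacetate | C=C/C(C)=C/C[C@@H]1C(=C)CC[C@@H]2C(COC(C)=O)(COC(C)=O)CCC[C@@]12C | target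

**Step count**
Total step count: 9. Longest linear sequence: 9 steps (fully linear from 1).

**Steps most likely to fail**

Step 1 (chemoselective cleavage). The selectivity for C12=C13 over C8=C17 rests on the electron-poor alkene reacting faster with permanganate, and the aldehyde can be over-oxidised. Fallback: set out from 1 and use the C14 hydroxyl to steer the oxidant. Stoichiometric OsO4/TMEDA (CH2Cl2, −78 °C, then aq. NaHSO3) dihydroxylates only the allylic-alcohol alkene by hydrogen-bond delivery and gives 12,13-dihydroxy-12,13-dihydroandrographolide F1. NaIO4 (THF/H2O, 0 °C) then cleaves the glycol to aldehyde 2, where the route is rejoined.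

Step 4 (ring-opening direction of the cyclic thionocarbonate). The six-membered ring may fragment slowly or partly at C19–O. Fallback: set out from 3 and use an acyclic xanthate, which removes the regiochemical question. TBSCl/imidazole (DMF, 0 °C) gives the 19-O-tert-butyldimethylsilyl ether F2. NaH, CS2, then MeI (THF) gives the C3 S-methyl xanthate F3. Bu3SnH/AIBN (PhMe, 110 °C) gives the 3-deoxy silyl ether F4, and TBAF (THF) returns carbinol 6.

Step 5 (the proposed new C–H silylation/oxidation). The primary carbinol may give a dialkoxysilane, C–H cleavage may be slow, or iridium hydrides may isomerise the exocyclic alkene. Fallback with known chemistry: set out from 3 and let the secondary C3 hydroxyl direct, as established for 3-hydroxy-4-methyl terpenoids, then remove the C3 oxygen afterwards.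
- AcCl/2,4,6-collidine (CH2Cl2, −78 °C) gives the 19-O-acetate F5.
- Et2SiH2 with [Ir(cod)OMe]2 gives the C3 diethylsilyl ether F6.
- [Ir(cod)OMe]2/3,4,7,8-Me4-1,10-phenanthroline/norbornene (THF, 80–100 °C) closes the O3–Si–C18 oxasilolane F7.
- H2O2/KHCO3 gives the 3,18-diol 19-acetate F8.
- 1,1'-Thiocarbonyldiimidazole gives the 3,18-cyclic thionocarbonate 19-acetate F9.
- Bu3SnH/AIBN gives the 3-deoxy 18-O-stannylthiocarbonate 19-acetate F10.
- NaOH in MeOH/THF cleaves the thiocarbonate and the acetate to diol 9, where the route is rejoined.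

**Further compounds**
F1 | step 1 | 12,13-dihydroxy-12,13-dihydroandrographolide (both new hydroxyls syn to the C14 hydroxyl) | O=C3OC[C@@H](O)[C@]3(O)[C@H](O)C[C@@H]1C(=C)CC[C@@H]2[C@](C)(CO)[C@H](O)CC[C@@]12C
F2 | step 4 | 19-O-tert-butyldimethylsilyl ether of diol 3 | COC(OC)C[C@@H]1C(=C)CC[C@@H]2[C@](C)(CO[Si](C)(C)C(C)(C)C)[C@H](O)CC[C@@]12C
F3 | step 4 | 3-O-[(methylsulfanyl)thiocarbonyl] derivative (S-methyl xanthate) of F2 | COC(OC)C[C@@H]1C(=C)CC[C@@H]2[C@](C)(CO[Si](C)(C)C(C)(C)C)[C@H](OC(=S)SC)CC[C@@]12C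
F4 | step 4 | 19-O-tert-butyldimethylsilyl ether of carbinol 6 | COC(OC)C[C@@H]1C(=C)CC[C@@H]2[C@](C)(CO[Si](C)(C)C(C)(C)C)CCC[C@@]12C
F5 | step 5 | 19-O-acetate of diol 3 | COC(OC)C[C@@H]1C(=C)CC[C@@H]2[C@](C)(COC(C)=O)[C@H](O)CC[C@@]12C
F6 | step 5 | 3-O-(diethylsilyl) ether of F5 | COC(OC)C[C@@H]1C(=C)CC[C@@H]2[C@](C)(COC(C)=O)[C@H](O[SiH](CC)CC)CC[C@@]12C
F7 | step 5 | oxasilolane with SiEt2 bridging O3 and C18, 19-acetate | COC(OC)C[C@@H]1C(=C)CC[C@@H]2[C@@]3(COC(C)=O)C[Si](CC)(CC)O[C@@H]3CC[C@@]12C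
F8 | step 5 | 3,18-diol 19-acetate of the 12,12-dimethoxy tetranorlabd-8(17)-ene | COC(OC)C[C@@H]1C(=C)CC[C@@H]2[C@](CO)(COC(C)=O)[C@H](O)CC[C@@]12C
F9 | step 5 | 3,18-cyclic thionocarbonate 19-acetate | COC(OC)C[C@@H]1C(=C)CC[C@@H]2[C@@]3(COC(C)=O)COC(=S)O[C@@H]3CC[C@@]12C
F10 | step 5 | 3-deoxy 18-O-[(tributylstannylsulfanyl)carbonyl] 19-acetate | COC(OC)C[C@@H]1C(=C)CC[C@@H]2[C@](COC(=O)S[Sn](CCCC)(CCCC)CCCC)(COC(C)=O)CCC[C@@]12C
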